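# Proposed total synthesis of the target through an allylsilane-terminated cation cyclisation

## Analysis of the target

The target is luteolin (rings A, C and B: a 5,7-dihydroxychromen-4-one with a catechol at C2) whose C6 carries, through one methylene group, a monocyclic terpenoid ring D. Ring D is a cyclohexane with D1 (CHOH), D2 (C=CH2), D3 (CH bearing the benzylic CH2), D4 (CMe2), D5 and D6 (CH2). It holds the only two stereocentres, D1 (S) and D3 (S), which are 1,3-related across the methylene-bearing carbon and trans to each other. The sensitive groups are the secondary allylic alcohol beside a 1,1-disubstituted alkene, the 5- and 7-hydroxyls that in acid can add to the protonated methylene, the catechol (air-sensitive as its phenolate) and the pyranone (a Michael acceptor). Three things make the synthesis hard: the D3–D4 bond joins a tertiary stereocentre to a quaternary carbon; the alkene must end exocyclic at D2 and nowhere else; and the C6–CH2 bond has to be made at an arene position flanked by two oxygen substituents, in competition with C8. The strategy rests on one feature: the D3–D4 bond lies one atom away from the exocyclic alkene. D4 can therefore be a tertiary cation and D3 the gamma carbon of an allylsilane whose silicon sits on the future methylene carbon, so that C–C bond formation, ring closure, the D3 configuration and the position of the alkene are settled in one event. Rings A to C are bought as luteolin, so the effort goes into ring D.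

## Retrosynthetic reasoning

**Unmasking.** Target 25 is traced back to 24, in which the four silyl ethers and the 5-acetate are removed by fluoride and mild base. Only fluoride- and base-labile groups are used, because acid would bring the phenols, the allylic alcohol and the methylene group to react with each other.

**C6–CH2 bond.** 24 is cut between C6 of ring A and the benzylic carbon into the primary iodide 18 (through its zinc reagent 23) and the aryl iodide 22. This is the only bond that joins a bought ring system to the terpenoid part, so the route becomes convergent. The forward reaction has to couple a beta-branched primary alkylzinc with a di-ortho-substituted aryl iodide, so no acidic proton may remain; the 5-hydroxyl is therefore capped as an acetate.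

**Aryl partner.** 22 goes back through the 6-iodide 21 and the tris-silyl ether 20 to luteolin 19. The 5-hydroxyl stays free in 20 because it is chelated to the carbonyl group, and with O7 capped the halogenation is expected at C6, ortho to that phenol.

**Ring D functional groups.** 18 comes from the primary alcohol 17, and 17 from the doubly silylated ring 16 by removal of the less hindered primary silyl ether.

**Key disconnection, D3–D4.** 16 is opened between D3 and D4 to the (Z)-allylsilane tertiary carbinol 13. This bond is the hindered one. Made from a tertiary cation inside a six-membered transition state, it needs no intermolecular attack on a quaternary centre, and the silicon fixes where the alkene appears. Two protecting-group choices on 13 belong to this step: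

- The primary oxygen is a silyl ether and not an ester. A 4-acyloxy-but-2-enylsilane can lose silicon and carboxylate to a diene under a Lewis acid.
- The D1 oxygen carries a triisopropylsilyl group. Its bulk disfavours the in-plane position next to the CH2SiMe3 arm, and it makes capture of the cation by this oxygen unproductive.

**Allylsilane.** 13 comes from the diol 12 by silylation of the primary hydroxyl. 12 comes from the iodoalkene 10 and the Grignard reagent 11, and 10 from the alkynediol 8 by hydroxyl-directed trans-hydroalumination. Directing the metal from the primary hydroxyl places it on D2, cis to the CH2OH arm, which is the geometry the chair transition state needs.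

**D1 stereocentre.** 8 goes back through 7 and 6 to the ynone 5. The carbinol is set by catalytic asymmetric transfer hydrogenation of the alkynyl ketone, a reagent-controlled step that gives either enantiomer from the same ketone.

**Carbon skeleton.** 5 is cut at the ketone into the propargyl silyl ether 1 and the lactone 2, which already contains D4 with both methyl groups and its oxygen, and D5 and D6.

## Alternatives that were turned down

**Alternative 1:** Disconnection at D1–D2. The open-chain aldehyde–iodoalkene A1 (D1 as aldehyde, D2 as the iodine-bearing carbon of a 2-iodoalkene, the flavone attached as its tetra-MOM ether) would be closed with CrCl2 and catalytic NiCl2 in a Nozaki–Hiyama–Kishi reaction to the tetra-MOM ether A2 of the target.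
- For it: the alkenylchromium species forms only at the C–I bond and adds to the aldehyde in the presence of the pyranone. Ring, free carbinol and methylene group arise in one step, without a protecting group at D1 and without cationic intermediates. Because D3 would already be in place, a wrong configuration at D1 could be mended by oxidation and reduction. On this point the alternative is stronger: in the chosen route a wrong facial choice is written into D3.
- Against it: the difficult bond, D3–D4, is not made by the key step. It and the D3 configuration would have to be built in open chain, beside a vinyl iodide and a bulky arylmethyl group. D1 is then controlled only by 1,3-induction across an sp2 carbon. The whole flavone is carried through the longest linear sequence, and four MOM ethers need acid at the end, which endangers the allylic alcohol and invites the 5- or 7-hydroxyl to add to the methylene group.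
- In its place the chosen strategy makes the hindered bond intramolecularly, sets D3 in the same event, keeps the flavone out of the sequence until the penultimate step and ends without acid.

**Alternative 2:** Ring A is built last by a Danheiser benzannulation. The pyranonyl diazo ketone A3 would be irradiated (Wolff rearrangement to a vinylketene) in the presence of the ring D ynol silyl ether A4. Cycloaddition to a cyclobutenone, then heating (four-electron ring opening, six-electron closure) would form C5–C6, C7–C8 and C4a–C5 and give the flavone A5 with the 5-hydroxyl free and O7 silylated.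
- For it: the substituent is placed at C6 by the alkyne, not by a halogenation; the 5- and 7-oxygens emerge differentiated; and no cross-coupling at a di-ortho-substituted arene is needed. On these three points it is stronger than the chosen route.
- Against it: it rebuilds a ring that is available in luteolin 19. A3 needs several steps and diazo chemistry, and the pyranone chromophore competes for light. The exocyclic alkene of A4 can itself react with a ketene. A4 is an acid-sensitive ynol ether that must be made from a hindered ring D precursor. The ring B MOM ethers again need acid. Above all, the alternative does not construct ring D, so the stereochemical problem is only moved to the synthesis of A4.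
- In its place the chosen strategy spends its steps on ring D and leaves the C6 position to an iodination that is expected to prefer C6.

**Alternative 3:** Ring C is built last by a carbonylative annulation. The iodophenol A6 (from a mirror-symmetric phenol, so that ortho-iodination has one outcome), the ring B alkyne A7 and carbon monoxide A8 would be combined with PdCl2(PPh3)2 and Et2NH. Acylpalladium formation, alkynylation and amine-mediated 6-endo closure form C4a–C4, C4–C3 and O1–C2 and give A9.
- For it: the C6 regiochemistry is secured by symmetry, three components are joined in one flask, and the conditions are mild. On regiochemical certainty it is stronger than the chosen route.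
- Against it: ring D must still be joined to a phloroglucinol core, which is the same hindered sp3–sp2 bond made earlier. The three oxygens of that core must be differentiated. The aryl iodide is flanked by two oxygen substituents. The intermediate alkynyl ketone can close 5-exo to an aurone. Four MOM ethers need acid at the end. As with Alternative 2, ring D itself is not addressed.
- In its place the chosen strategy uses luteolin 19 whole and needs three steps on the aromatic side.

Key step: step 8

## Route

Assumption: compounds 1 and 2 are taken as purchasable, and the (S,S)-ligand of step 2 is taken to give the (S)-carbinol, as is usual for this catalyst class with alkynyl ketones; were the sense opposite, the enantiomeric ligand would be used.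

Step 1
Reactants: 1 tert-butyldimethyl(prop-2-yn-1-yloxy)silane; 2 5,5-dimethyldihydrofuran-2(3H)-one
Product: 5 1-(tert-butyldimethylsilyloxy)-7-hydroxy-7-methyloct-2-yn-4-one, via lithium acetylide 3 (not isolated), via lithium lactolate 4 (not isolated)
Conditions: n-BuLi (1.05 equiv), THF, −78 °C; then 2, −78 °C; AcOH quench at −78 °C
Reagents that add atoms: none
Why: Acetylide addition to a lactone: 3 adds once to the carbonyl group and the tetrahedral lactolate 4 holds at −78 °C, so the ynone is released only on the cold quench and cannot take up a second acetylide; the future D4 with both methyl groups and its oxygen is in place from the first step.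

Step 2
Reactants: 5 1-(tert-butyldimethylsilyloxy)-7-hydroxy-7-methyloct-2-yn-4-one
Product: 6 (4S)-1-(tert-butyldimethylsilyloxy)-7-methyloct-2-yne-4,7-diol
Conditions: Ru(p-cymene)[(S,S)-TsNCH(Ph)CH(Ph)NH] (2 mol%), i-PrOH, rt
Reagents that add atoms: none
Why: Noyori asymmetric transfer hydrogenation of an alkynyl ketone: in the bifunctional hydride transfer the alkyne takes the place that an aryl group takes in aryl ketones, so the (S,S)-ligand should deliver hydride to the face that gives the (4S)-carbinol (D1); the base-free medium spares the ynone and the tertiary hydroxyl is a spectator.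

Step 3
Reactants: 6 (4S)-1-(tert-butyldimethylsilyloxy)-7-methyloct-2-yne-4,7-diol
Product: 7 (5S)-8-(tert-butyldimethylsilyloxy)-2-methyl-5-(triisopropylsilyloxy)oct-6-yn-2-ol
Conditions: TIPSOTf (1.05 equiv), 2,6-lutidine, CH2Cl2, −78 °C
Reagents that add atoms: triisopropylsilyl trifluoromethanesulfonate, CC(C)[Si](C(C)C)(C(C)C)OS(=O)(=O)C(F)(F)F
Why: Silyl ether formation: at −78 °C the silyl triflate discriminates the unhindered propargylic secondary hydroxyl from the tertiary one; the D1 oxygen must be capped before step 5 so that only the primary hydroxyl can direct the hydroalumination, and the bulky group is chosen for its role in step 8.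

Step 4
Reactants: 7 (5S)-8-(tert-butyldimethylsilyloxy)-2-methyl-5-(triisopropylsilyloxy)oct-6-yn-2-ol
Product: 8 (4S)-7-methyl-4-(triisopropylsilyloxy)oct-2-yne-1,7-diol
Conditions: CSA (0.1 equiv), MeOH–CH2Cl2, 0 °C
Reagents that add atoms: none
Why: Acid-catalysed methanolysis of a silyl ether: the primary TBS ether is cleaved far faster than the secondary TIPS ether, and the mild sulfonic acid in methanol does not ionise the tertiary or the propargylic C–O bond.

Step 5
Reactants: 8 (4S)-7-methyl-4-(triisopropylsilyloxy)oct-2-yne-1,7-diol
Product: 10 (2Z,4S)-3-iodo-7-methyl-4-(triisopropylsilyloxy)oct-2-ene-1,7-diol, via vinylalanate 9 (not isolated)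
Conditions: NaAlH2(OCH2CH2OMe)2 (Red-Al, 3 equiv), THF, 0 °C; then I2, THF, −78 to 0 °C
Reagents that add atoms: iodine, II
Why: Hydroxyl-directed trans-hydroalumination of a propargylic alcohol followed by iodinolysis: the aluminium alkoxide delivers hydride to C2 (D3) and aluminium ends on C3 (D2) in the five-membered alanate 9, and iodine replaces aluminium with retention, which puts iodine on D2 cis to the CH2OH arm; the low temperature is meant to prevent beta-elimination of the silyloxy group from 9 to an allene.

Step 6
Reactants: 10 (2Z,4S)-3-iodo-7-methyl-4-(triisopropylsilyloxy)oct-2-ene-1,7-diol; 11 (trimethylsilyl)methylmagnesium chloride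
Product: 12 (2Z,4S)-7-methyl-3-[(trimethylsilyl)methyl]-4-(triisopropylsilyloxy)oct-2-ene-1,7-diol
Conditions: 11 (5 equiv), Pd(PPh3)4 (5 mol%), THF, rt to 45 °C
Reagents that add atoms: none
Why: Kumada coupling: the alkenyl iodide couples with the Grignard reagent, which has no beta hydrogen, with retention of alkene geometry, the two hydroxyls being carried as magnesium alkoxides; this gives the (Z)-allylsilane with CH2SiMe3 on D2 cis to the CH2OH arm.

Step 7
Reactants: 12 (2Z,4S)-7-methyl-3-[(trimethylsilyl)methyl]-4-(triisopropylsilyloxy)oct-2-ene-1,7-diol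
Product: 13 (5S,6Z)-8-(tert-butyldimethylsilyloxy)-2-methyl-5-(triisopropylsilyloxy)-6-[(trimethylsilyl)methyl]oct-6-en-2-ol
Conditions: TBSCl (1.1 equiv), imidazole, CH2Cl2, 0 °C
Reagents that add atoms: tert-butyldimethylsilyl chloride, CC(C)(C)[Si](C)(C)Cl
Why: Selective silylation: the primary allylic hydroxyl reacts while the tertiary carbinol, needed free for ionisation, does not; a silyl ether is preferred to an ester here because an allylic ester in this position could leave together with silicon under a Lewis acid.

Step 8
Reactants: 13 (5S,6Z)-8-(tert-butyldimethylsilyloxy)-2-methyl-5-(triisopropylsilyloxy)-6-[(trimethylsilyl)methyl]oct-6-en-2-ol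
Product: 16 tert-butyl{[(1S,5S)-2,2-dimethyl-6-methylidene-5-(triisopropylsilyloxy)cyclohexyl]methoxy}dimethylsilane, via tertiary cation 14 (not isolated), via beta-silyl cation 15 (not isolated)
Conditions: SnCl4 (1.2 equiv), 2,6-di-tert-butyl-4-methylpyridine (0.3 equiv), CH2Cl2, −78 °C
Reagents that add atoms: none
Why: SnCl4 binds the tertiary hydroxyl and the C–O bond ionises to the D4 cation 14, while the hindered pyridine takes up adventitious HCl so that the allylsilane is not protodesilylated. The cation is captured at D3 by the (Z)-allylsilane, anti to silicon (SE2'), which gives the beta-silyl cation 15, and loss of Me3Si to the tin-bound hydroxide unveils the D2 methylene; the closest known reaction types are the allylsilane-terminated cation–olefin cyclisation and the Lewis acid allylation of tertiary carbinols by allylsilanes (Hosomi–Sakurai manifold). Ring D closes in the 6-endo mode with respect to the D2=D3 alkene through a chair-like transition state, and attack at D3 instead of D2 is dictated by silicon, since only this regiochemistry places the positive charge beta to the C–Si bond. The D3–D4 bond, the ring and the D3 stereocentre form at once, and no endocyclic alkene isomer can arise because the double bond is created only where silicon leaves. D3 is set relative to the D1 carbinol: the CH2OTBS group, trans to D1 on the alkene, is equatorial in the chair, and the OTIPS group is expected to stand pseudoaxial, because in the plane of the alkene it would be eclipsed with the CH2SiMe3 arm (allylic 1,2-strain, raised by the bulk of the triisopropylsilyl group); a pseudoaxial D1–O bond and an equatorial D3 substituent give the 1,3-trans ring. The step needs chemoselective ionisation at the tertiary carbinol and a cation that meets no other nucleophile: the primary oxygen is therefore a silyl ether, which does not leave, and the D1 oxygen carries the bulky silyl group, so that its attack on the cation stays reversible.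

Step 9
Reactants: 16 tert-butyl{[(1S,5S)-2,2-dimethyl-6-methylidene-5-(triisopropylsilyloxy)cyclohexyl]methoxy}dimethylsilane
Product: 17 [(1S,5S)-2,2-dimethyl-6-methylidene-5-(triisopropylsilyloxy)cyclohexyl]methanol
Conditions: HF·pyridine, pyridine, THF, 0 °C to rt
Reagents that add atoms: none
Why: Desilylation graded by sterics: buffered HF·pyridine removes the primary TBS ether and leaves the secondary TIPS ether, without a strong protic acid that could move the exocyclic alkene into the ring.

Step 10
Reactants: 17 [(1S,5S)-2,2-dimethyl-6-methylidene-5-(triisopropylsilyloxy)cyclohexyl]methanol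
Product: 18 {[(1S,3S)-3-(iodomethyl)-4,4-dimethyl-2-methylidenecyclohexyl]oxy}triisopropylsilane
Conditions: I2, PPh3, imidazole, toluene, rt to 50 °C
Reagents that add atoms: iodine, II
Why: Appel reaction: the alkoxyphosphonium ion of the primary alcohol is displaced by iodide; the beta-branched carbon slows the SN2 step, hence the warming, and no stereocentre is touched.

Step 11
Reactants: 19 luteolin
Product: 20 5-hydroxy-7-(triisopropylsilyloxy)-2-[3,4-bis(triisopropylsilyloxy)phenyl]-4H-chromen-4-one
Conditions: TIPSCl (3.5 equiv), imidazole, DMF, rt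
Reagents that add atoms: triisopropylsilyl chloride, CC(C)[Si](Cl)(C(C)C)C(C)C
Why: Silylation of phenols: the 7-, 3'- and 4'-hydroxyls react, whereas the 5-hydroxyl, held in a hydrogen bond to the C4 carbonyl and peri-hindered, stays free; TIPS ethers are used because they should survive methanol, chloride and warm zinc halide solutions better than TBS ethers.

Step 12
Reactants: 20 5-hydroxy-7-(triisopropylsilyloxy)-2-[3,4-bis(triisopropylsilyloxy)phenyl]-4H-chromen-4-one
Product: 21 5-hydroxy-6-iodo-7-(triisopropylsilyloxy)-2-[3,4-bis(triisopropylsilyloxy)phenyl]-4H-chromen-4-one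
Conditions: BnMe3N ICl2 (1.05 equiv), CaCO3, CH2Cl2–MeOH, rt
Reagents that add atoms: benzyltrimethylammonium dichloroiodate, C[N+](C)(C)Cc1ccccc1.Cl[I-]Cl
Why: Electrophilic aromatic iodination: with the 5-hydroxyl free and O7 capped, dichloroiodate salts iodinate 5,7-dioxygenated flavones at C6, ortho to the phenol, in preference to C8; CaCO3 takes up the HCl and ring B, shielded by two bulky silyl ethers, is not attacked.

Step 13
Reactants: 21 5-hydroxy-6-iodo-7-(triisopropylsilyloxy)-2-[3,4-bis(triisopropylsilyloxy)phenyl]-4H-chromen-4-one
Product: 22 6-iodo-4-oxo-7-(triisopropylsilyloxy)-2-[3,4-bis(triisopropylsilyloxy)phenyl]-4H-chromen-5-yl acetate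
Conditions: Ac2O, Et3N, DMAP (cat.), CH2Cl2, rt
Reagents that add atoms: acetic anhydride, CC(=O)OC(C)=O
Why: Acylation of a phenol under nucleophilic catalysis: capping the chelated 5-hydroxyl removes the only acidic proton that could quench the alkylzinc reagent of step 14.

Step 14
Reactants: 18 {[(1S,3S)-3-(iodomethyl)-4,4-dimethyl-2-methylidenecyclohexyl]oxy}triisopropylsilane; 22 6-iodo-4-oxo-7-(triisopropylsilyloxy)-2-[3,4-bis(triisopropylsilyloxy)phenyl]-4H-chromen-5-yl acetate
Product: 24 6-{[(1S,5S)-2,2-dimethyl-6-methylidene-5-(triisopropylsilyloxy)cyclohexyl]methyl}-4-oxo-7-(triisopropylsilyloxy)-2-[3,4-bis(triisopropylsilyloxy)phenyl]-4H-chromen-5-yl acetate, via alkylzinc iodide 23 (not isolated)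
Conditions: 18, Zn dust, LiCl, THF, 40 °C; then 22 (1.3 equiv), Pd(OAc)2 (5 mol%), SPhos (10 mol%), THF–NMP, 40 °C
Reagents that add atoms: none
Why: Negishi coupling: zinc inserts into the primary C–I bond to give 23, a homoallylic zinc reagent without a beta leaving group, and an electron-rich biarylphosphine–palladium catalyst couples it with the di-ortho-substituted aryl iodide, reductive elimination outrunning beta-hydride elimination; the acetate, the silyl ethers and the pyranone are inert to an alkylzinc halide.

Step 15
Reactants: 24 6-{[(1S,5S)-2,2-dimethyl-6-methylidene-5-(triisopropylsilyloxy)cyclohexyl]methyl}-4-oxo-7-(triisopropylsilyloxy)-2-[3,4-bis(triisopropylsilyloxy)phenyl]-4H-chromen-5-yl acetate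
Product: 25 2-(3,4-dihydroxyphenyl)-5,7-dihydroxy-6-{[(1S,5S)-5-hydroxy-2,2-dimethyl-6-methylidenecyclohexyl]methyl}-4H-chromen-4-one
Conditions: TBAF (8 equiv), THF, 0 °C to rt, argon; then K2CO3 (cat.), MeOH, rt; aq NH4Cl
Reagents that add atoms: none
Why: Fluoride desilylation and transesterification: fluoride cleaves the three aryl and the one alkyl TIPS ether and catalytic carbonate in methanol removes the 5-acetate; no acid is used, so the allylic alcohol, the exocyclic alkene and the neighbouring phenols are not brought to react with each other, and neither stereocentre is touched.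

## Compound list

1 | tert-butyldimethyl(prop-2-yn-1-yloxy)silane | C#CCO[Si](C)(C)C(C)(C)C | starting material
2 | 5,5-dimethyldihydrofuran-2(3H)-one | CC1(C)CCC(=O)O1 | starting material
3 | [3-(tert-butyldimethylsilyloxy)prop-1-yn-1-yl]lithium (lithium acetylide) | [Li]C#CCO[Si](C)(C)C(C)(C)C | intermediate
4 | lithium 2-[3-(tert-butyldimethylsilyloxy)prop-1-yn-1-yl]-5,5-dimethyltetrahydrofuran-2-olate (lithium lactolate) | [Li+].[O-]C1(C#CCO[Si](C)(C)C(C)(C)C)CCC(C)(C)O1 | intermediate
5 | 1-(tert-butyldimethylsilyloxy)-7-hydroxy-7-methyloct-2-yn-4-one | CC(C)(O)CCC(=O)C#CCO[Si](C)(C)C(C)(C)C | intermediate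
6 | (4S)-1-(tert-butyldimethylsilyloxy)-7-methyloct-2-yne-4,7-diol | CC(C)(O)CC[C@H](O)C#CCO[Si](C)(C)C(C)(C)C | intermediate
7 | (5S)-8-(tert-butyldimethylsilyloxy)-2-methyl-5-(triisopropylsilyloxy)oct-6-yn-2-ol | CC(C)(O)CC[C@H](O[Si](C(C)C)(C(C)C)C(C)C)C#CCO[Si](C)(C)C(C)(C)C | intermediate
8 | (4S)-7-methyl-4-(triisopropylsilyloxy)oct-2-yne-1,7-diol | CC(C)(O)CC[C@H](O[Si](C(C)C)(C(C)C)C(C)C)C#CCO | intermediate
9 | sodium cyclic alkoxy(alkenyl)bis(2-methoxyethoxy)aluminate of 8 (vinylalanate; tertiary hydroxyl drawn protonated) | [Na+].COCCO[Al-]1(OCCOC)OCC=C1[C@H](CCC(C)(C)O)O[Si](C(C)C)(C(C)C)C(C)C | intermediate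
10 | (2Z,4S)-3-iodo-7-methyl-4-(triisopropylsilyloxy)oct-2-ene-1,7-diol | CC(C)(O)CC[C@H](O[Si](C(C)C)(C(C)C)C(C)C)/C(I)=C/CO | intermediate
11 | (trimethylsilyl)methylmagnesium chloride | C[Si](C)(C)C[Mg]Cl | starting material
12 | (2Z,4S)-7-methyl-3-[(trimethylsilyl)methyl]-4-(triisopropylsilyloxy)oct-2-ene-1,7-diol | CC(C)(O)CC[C@H](O[Si](C(C)C)(C(C)C)C(C)C)/C(C[Si](C)(C)C)=C/CO | intermediate
13 | (5S,6Z)-8-(tert-butyldimethylsilyloxy)-2-methyl-5-(triisopropylsilyloxy)-6-[(trimethylsilyl)methyl]oct-6-en-2-ol | CC(C)(O)CC[C@H](O[Si](C(C)C)(C(C)C)C(C)C)/C(C[Si](C)(C)C)=C/CO[Si](C)(C)C(C)(C)C | intermediate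
14 | tertiary (D4) cation from 13 | C[C+](C)CC[C@H](O[Si](C(C)C)(C(C)C)C(C)C)/C(C[Si](C)(C)C)=C/CO[Si](C)(C)C(C)(C)C | intermediate
15 | cyclised beta-silyl (D2) cation | C[Si](C)(C)C[C+]1[C@@H](CO[Si](C)(C)C(C)(C)C)C(C)(C)CC[C@@H]1O[Si](C(C)C)(C(C)C)C(C)C | intermediate
16 | tert-butyl{[(1S,5S)-2,2-dimethyl-6-methylidene-5-(triisopropylsilyloxy)cyclohexyl]methoxy}dimethylsilane (trans ring D) | C=C1[C@@H](CO[Si](C)(C)C(C)(C)C)C(C)(C)CC[C@@H]1O[Si](C(C)C)(C(C)C)C(C)C | intermediate
17 | [(1S,5S)-2,2-dimethyl-6-methylidene-5-(triisopropylsilyloxy)cyclohexyl]methanol | C=C1[C@@H](CO)C(C)(C)CC[C@@H]1O[Si](C(C)C)(C(C)C)C(C)C | intermediate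
18 | {[(1S,3S)-3-(iodomethyl)-4,4-dimethyl-2-methylidenecyclohexyl]oxy}triisopropylsilane | C=C1[C@@H](CI)C(C)(C)CC[C@@H]1O[Si](C(C)C)(C(C)C)C(C)C | intermediate
19 | luteolin | O=c1cc(-c2ccc(O)c(O)c2)oc2cc(O)cc(O)c12 | starting material
20 | 5-hydroxy-7-(triisopropylsilyloxy)-2-[3,4-bis(triisopropylsilyloxy)phenyl]-4H-chromen-4-one | O=c1cc(-c2ccc(O[Si](C(C)C)(C(C)C)C(C)C)c(O[Si](C(C)C)(C(C)C)C(C)C)c2)oc2cc(O[Si](C(C)C)(C(C)C)C(C)C)cc(O)c12 | intermediate
21 | 5-hydroxy-6-iodo-7-(triisopropylsilyloxy)-2-[3,4-bis(triisopropylsilyloxy)phenyl]-4H-chromen-4-one | O=c1cc(-c2ccc(O[Si](C(C)C)(C(C)C)C(C)C)c(O[Si](C(C)C)(C(C)C)C(C)C)c2)oc2cc(O[Si](C(C)C)(C(C)C)C(C)C)c(I)c(O)c12 | intermediate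
22 | 6-iodo-4-oxo-7-(triisopropylsilyloxy)-2-[3,4-bis(triisopropylsilyloxy)phenyl]-4H-chromen-5-yl acetate | O=c1cc(-c2ccc(O[Si](C(C)C)(C(C)C)C(C)C)c(O[Si](C(C)C)(C(C)C)C(C)C)c2)oc2cc(O[Si](C(C)C)(C(C)C)C(C)C)c(I)c(OC(C)=O)c12 | intermediate
23 | {[(1S,6S)-2,2-dimethyl-6-methylidene... ring D]methyl}zinc iodide: [(1S,5S)-2,2-dimethyl-6-methylidene-5-(triisopropylsilyloxy)cyclohexyl]methylzinc iodide | C=C1[C@@H](C[Zn]I)C(C)(C)CC[C@@H]1O[Si](C(C)C)(C(C)C)C(C)C | intermediate
24 | 6-{[(1S,5S)-2,2-dimethyl-6-methylidene-5-(triisopropylsilyloxy)cyclohexyl]methyl}-4-oxo-7-(triisopropylsilyloxy)-2-[3,4-bis(triisopropylsilyloxy)phenyl]-4H-chromen-5-yl acetate | C=C1[C@@H](Cc2c(O[Si](C(C)C)(C(C)C)C(C)C)cc3oc(-c4ccc(O[Si](C(C)C)(C(C)C)C(C)C)c(O[Si](C(C)C)(C(C)C)C(C)C)c4)cc(=O)c3c2OC(C)=O)C(C)(C)CC[C@@H]1O[Si](C(C)C)(C(C)C)C(C)C | intermediate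
25 | 2-(3,4-dihydroxyphenyl)-5,7-dihydroxy-6-{[(1S,5S)-5-hydroxy-2,2-dimethyl-6-methylidenecyclohexyl]methyl}-4H-chromen-4-one | C=C1[C@@H](Cc2c(O)cc3oc(-c4ccc(O)c(O)c4)cc(=O)c3c2O)C(C)(C)CC[C@@H]1O | target

## Step count and least certain steps

Total: 15 steps. Longest linear sequence: 12 steps (steps 1 to 10, 14 and 15); steps 11 to 13 form the three-step side branch from luteolin.

**Step 8 (key step).** What is most likely to go wrong is the facial selection at D3 relative to D1. Ring closure through the chair in which the D1 silyloxy group is equatorial gives the 1,3-cis ring. That chair keeps the C–O bond out of alignment with the alkene pi system (a more nucleophilic alkene, a better stabilised developing cation) and keeps the oxygen away from the SiMe3 group on the same face, so it competes seriously with the pseudoaxial arrangement on which the plan relies. Lesser risks are protodesilylation of the allylsilane by acid formed from SnCl4 and the carbinol, and loss of the D4 cation by elimination.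

Fallback: the mirror-image carbinol is cyclised through the all-equatorial chair and D1 is inverted afterwards. It sets out from ynone 5. Transfer hydrogenation with the (R,R)-ligand gives (4R)-1-(tert-butyldimethylsilyloxy)-7-methyloct-2-yne-4,7-diol F1. The operations of steps 3 to 7 then give in turn the (5R)-bis-silyl ether F2, the (4R)-alkynediol F3, the (2Z,4R)-iodoalkene diol F4, the (2Z,4R)-allylsilane diol F5 and the (5R,6Z)-allylsilane carbinol F6. Cyclisation under the conditions of step 8 gives the cis ring silyl ether F7, with D3 as in the target and D1 inverted. TBAF removes both silyl groups to give the cis-diol F8, and TBSCl with imidazole caps the primary hydroxyl again to give the cis-carbinol F9. A Mitsunobu reaction (4-nitrobenzoic acid, PPh3, DIAD) inverts D1 and gives the trans 4-nitrobenzoate F10. K2CO3 in MeOH frees the trans-carbinol F11, and TIPSOTf with 2,6-lutidine brings the sequence back to the route at 16.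

**Step 14.** The coupling joins a beta-branched primary alkylzinc to an aryl iodide flanked by an acetate and a bulky silyl ether. Slow transmetalation and reductive elimination would leave time for beta-hydride elimination of the alkylpalladium and for reduction of the aryl iodide, and warm zinc halide and LiCl may cleave the aryl silyl ether at O7.

Fallback: a B-alkyl Suzuki–Miyaura coupling, which transfers the alkyl group from a borate and tolerates the free phenol. It sets out from iodide 18. Iodine–lithium exchange (t-BuLi, Et2O, −78 °C) and trapping with 9-methoxy-9-borabicyclo[3.3.1]nonane give the lithium B-alkyl-B-methoxy-9-borabicyclononanuide F12. This is coupled in the same flask with the unacetylated iodide 21 (PdCl2(dppf), K3PO4, DMF–water, rt to 50 °C) to give the 5-hydroxy coupled tetrakis-silyl ether F13. Fluoride treatment as in step 15 brings it back to the route at 25.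

**Step 15.** The hindered secondary TIPS ether beside the methylene group is cleaved much more slowly than the aryl silyl ethers. The tetra-phenolate would then sit for a long time in basic fluoride, where the catechol oxidises and the product is lost.

Fallback: the alkyl silyl ether is exchanged before the coupling for one that falls under the mildest fluoride conditions. It sets out from iodide 18. Buffered fluoride (TBAF, AcOH, THF) gives (1S,3S)-3-(iodomethyl)-4,4-dimethyl-2-methylidenecyclohexan-1-ol F14, which cannot close to a bicyclic ether because hydroxyl and iodomethyl group are trans. TESCl with imidazole gives the triethylsilyl ether iodide F15. Zinc insertion as in step 14 gives the alkylzinc iodide F16, and coupling with 22 gives the coupled acetate with a triethylsilyl ether at D1, F17. Short treatment with TBAF and AcOH at 0 °C, then catalytic K2CO3 in MeOH, brings it back to the route at 25.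

**Step 2.** The hydroxy ynone 5 can sit partly as its cyclic hemiketal, and the free tertiary hydroxyl can add to the activated alkyne; both would slow the hydrogen transfer and could lower the enantiomeric purity of D1, on which the configuration of D3 later depends.

Fallback: the tertiary hydroxyl is capped before the ketone is made. It sets out from lactone 2 (and acetylide 3 from 1). Opening with N,O-dimethylhydroxylamine hydrochloride and i-PrMgCl gives 4-hydroxy-N-methoxy-N,4-dimethylpentanamide F18, and TESCl with imidazole gives its triethylsilyl ether F19. Addition of 3 gives the silyl-protected ynone F20, transfer hydrogenation as in step 2 gives the (4S)-propargylic alcohol F21, and TIPSOTf with 2,6-lutidine gives the tris-silyl ether F22. CSA in MeOH removes the primary TBS and the tertiary triethylsilyl ether together and brings the sequence back to the route at 8.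

## Further compounds

F1 | step 8 | (4R)-1-(tert-butyldimethylsilyloxy)-7-methyloct-2-yne-4,7-diol | CC(C)(O)CC[C@@H](O)C#CCO[Si](C)(C)C(C)(C)C
F2 | step 8 | (5R)-8-(tert-butyldimethylsilyloxy)-2-methyl-5-(triisopropylsilyloxy)oct-6-yn-2-ol | CC(C)(O)CC[C@@H](O[Si](C(C)C)(C(C)C)C(C)C)C#CCO[Si](C)(C)C(C)(C)C
F3 | step 8 | (4R)-7-methyl-4-(triisopropylsilyloxy)oct-2-yne-1,7-diol | CC(C)(O)CC[C@@H](O[Si](C(C)C)(C(C)C)C(C)C)C#CCO
F4 | step 8 | (2Z,4R)-3-iodo-7-methyl-4-(triisopropylsilyloxy)oct-2-ene-1,7-diol | CC(C)(O)CC[C@@H](O[Si](C(C)C)(C(C)C)C(C)C)/C(I)=C/CO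
F5 | step 8 | (2Z,4R)-7-methyl-3-[(trimethylsilyl)methyl]-4-(triisopropylsilyloxy)oct-2-ene-1,7-diol | CC(C)(O)CC[C@@H](O[Si](C(C)C)(C(C)C)C(C)C)/C(C[Si](C)(C)C)=C/CO
F6 | step 8 | (5R,6Z)-8-(tert-butyldimethylsilyloxy)-2-methyl-5-(triisopropylsilyloxy)-6-[(trimethylsilyl)methyl]oct-6-en-2-ol | CC(C)(O)CC[C@@H](O[Si](C(C)C)(C(C)C)C(C)C)/C(C[Si](C)(C)C)=C/CO[Si](C)(C)C(C)(C)C
F7 | step 8 | tert-butyl{[(1S,5R)-2,2-dimethyl-6-methylidene-5-(triisopropylsilyloxy)cyclohexyl]methoxy}dimethylsilane (cis ring) | C=C1[C@@H](CO[Si](C)(C)C(C)(C)C)C(C)(C)CC[C@H]1O[Si](C(C)C)(C(C)C)C(C)C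
F8 | step 8 | (1R,3S)-3-(hydroxymethyl)-4,4-dimethyl-2-methylidenecyclohexan-1-ol (cis-diol) | C=C1[C@@H](CO)C(C)(C)CC[C@H]1O
F9 | step 8 | (1R,3S)-3-[(tert-butyldimethylsilyloxy)methyl]-4,4-dimethyl-2-methylidenecyclohexan-1-ol | C=C1[C@@H](CO[Si](C)(C)C(C)(C)C)C(C)(C)CC[C@H]1O
F10 | step 8 | (1S,3S)-3-[(tert-butyldimethylsilyloxy)methyl]-4,4-dimethyl-2-methylidenecyclohexyl 4-nitrobenzoate | C=C1[C@@H](CO[Si](C)(C)C(C)(C)C)C(C)(C)CC[C@@H]1OC(=O)c1ccc(cc1)[N+](=O)[O-]
F11 | step 8 | (1S,3S)-3-[(tert-butyldimethylsilyloxy)methyl]-4,4-dimethyl-2-methylidenecyclohexan-1-ol | C=C1[C@@H](CO[Si](C)(C)C(C)(C)C)C(C)(C)CC[C@@H]1O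
F12 | step 14 | lithium 9-{[(1S,5S)-2,2-dimethyl-6-methylidene-5-(triisopropylsilyloxy)cyclohexyl]methyl}-9-methoxy-9-borabicyclo[3.3.1]nonan-9-uide | [Li+].C=C1[C@@H](C[B-]2(OC)C3CCCC2CCC3)C(C)(C)CC[C@@H]1O[Si](C(C)C)(C(C)C)C(C)C
F13 | step 14 | 6-{[(1S,5S)-2,2-dimethyl-6-methylidene-5-(triisopropylsilyloxy)cyclohexyl]methyl}-5-hydroxy-7-(triisopropylsilyloxy)-2-[3,4-bis(triisopropylsilyloxy)phenyl]-4H-chromen-4-one | C=C1[C@@H](Cc2c(O[Si](C(C)C)(C(C)C)C(C)C)cc3oc(-c4ccc(O[Si](C(C)C)(C(C)C)C(C)C)c(O[Si](C(C)C)(C(C)C)C(C)C)c4)cc(=O)c3c2O)C(C)(C)CC[C@@H]1O[Si](C(C)C)(C(C)C)C(C)C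
F14 | step 15 | (1S,3S)-3-(iodomethyl)-4,4-dimethyl-2-methylidenecyclohexan-1-ol | C=C1[C@@H](CI)C(C)(C)CC[C@@H]1O
F15 | step 15 | triethyl{[(1S,3S)-3-(iodomethyl)-4,4-dimethyl-2-methylidenecyclohexyl]oxy}silane | C=C1[C@@H](CI)C(C)(C)CC[C@@H]1O[Si](CC)(CC)CC
F16 | step 15 | [(1S,5S)-2,2-dimethyl-6-methylidene-5-(triethylsilyloxy)cyclohexyl]methylzinc iodide | C=C1[C@@H](C[Zn]I)C(C)(C)CC[C@@H]1O[Si](CC)(CC)CC
F17 | step 15 | 6-{[(1S,5S)-2,2-dimethyl-6-methylidene-5-(triethylsilyloxy)cyclohexyl]methyl}-4-oxo-7-(triisopropylsilyloxy)-2-[3,4-bis(triisopropylsilyloxy)phenyl]-4H-chromen-5-yl acetate | C=C1[C@@H](Cc2c(O[Si](C(C)C)(C(C)C)C(C)C)cc3oc(-c4ccc(O[Si](C(C)C)(C(C)C)C(C)C)c(O[Si](C(C)C)(C(C)C)C(C)C)c4)cc(=O)c3c2OC(C)=O)C(C)(C)CC[C@@H]1O[Si](CC)(CC)CC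
F18 | step 2 | 4-hydroxy-N-methoxy-N,4-dimethylpentanamide | CON(C)C(=O)CCC(C)(C)O
F19 | step 2 | N-methoxy-N,4-dimethyl-4-(triethylsilyloxy)pentanamide | CON(C)C(=O)CCC(C)(C)O[Si](CC)(CC)CC
F20 | step 2 | 1-(tert-butyldimethylsilyloxy)-7-methyl-7-(triethylsilyloxy)oct-2-yn-4-one | CC[Si](CC)(CC)OC(C)(C)CCC(=O)C#CCO[Si](C)(C)C(C)(C)C
F21 | step 2 | (4S)-1-(tert-butyldimethylsilyloxy)-7-methyl-7-(triethylsilyloxy)oct-2-yn-4-ol | CC[Si](CC)(CC)OC(C)(C)CC[C@H](O)C#CCO[Si](C)(C)C(C)(C)C
F22 | step 2 | (4S)-1-(tert-butyldimethylsilyloxy)-7-methyl-7-(triethylsilyloxy)-4-(triisopropylsilyloxy)oct-2-yne | CC[Si](CC)(CC)OC(C)(C)CC[C@H](O[Si](C(C)C)(C(C)C)C(C)C)C#CCO[Si](C)(C)C(C)(C)C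
A1 | alternative 1 | open-chain aldehyde–iodoalkene with the tetra-MOM flavone on the D3 methylene | C=C(I)[C@@H](Cc2c(OCOC)cc3oc(-c4ccc(OCOC)c(OCOC)c4)cc(=O)c3c2OCOC)C(C)(C)CCC=O
A2 | alternative 1 | tetra-MOM ether of the target | C=C1[C@@H](Cc2c(OCOC)cc3oc(-c4ccc(OCOC)c(OCOC)c4)cc(=O)c3c2OCOC)C(C)(C)CC[C@@H]1O
A3 | alternative 2 | 6-(2-diazoacetyl)-2-[3,4-bis(methoxymethoxy)phenyl]-4H-pyran-4-one | [N-]=[N+]=CC(=O)c1cc(=O)cc(-c2ccc(OCOC)c(OCOC)c2)o1
A4 | alternative 2 | ring D ynol triisopropylsilyl ether with the D1 oxygen as TBS ether | C=C1[C@@H](CC#CO[Si](C(C)C)(C(C)C)C(C)C)C(C)(C)CC[C@@H]1O[Si](C)(C)C(C)(C)C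
A5 | alternative 2 | target with 7-O-triisopropylsilyl, 3',4'-di-O-MOM and D1 O-TBS protection | C=C1[C@@H](Cc2c(O[Si](C(C)C)(C(C)C)C(C)C)cc3oc(-c4ccc(OCOC)c(OCOC)c4)cc(=O)c3c2O)C(C)(C)CC[C@@H]1O[Si](C)(C)C(C)(C)C
A6 | alternative 3 | 2-iodo-3,5-bis(methoxymethoxy)-4-(ring D methyl)phenol with the D1 oxygen as TBS ether | C=C1[C@@H](Cc2c(OCOC)cc(O)c(I)c2OCOC)C(C)(C)CC[C@@H]1O[Si](C)(C)C(C)(C)C
A7 | alternative 3 | 4-ethynyl-1,2-bis(methoxymethoxy)benzene | C#Cc1ccc(OCOC)c(OCOC)c1
A8 | alternative 3 | carbon monoxide | [C-]#[O+]
A9 | alternative 3 | tetra-MOM TBS ether of the target | C=C1[C@@H](Cc2c(OCOC)cc3oc(-c4ccc(OCOC)c(OCOC)c4)cc(=O)c3c2OCOC)C(C)(C)CC[C@@H]1O[Si](C)(C)C(C)(C)C
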